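## Retrosynthetic overview

1. The route rests on ring C, the pyran O1–C2–C3–C4–C4a–C8a fused to ring A. It is a 2,4-diaryl-3-oxychroman with ring B on C2, oxygen on C3 and C6' of ring D on C4. This is the retron of an oxa-[4+2] union of a ring A ortho-quinone methide (O1=C8a–C4a=C4) with an E-configured 2-arylvinyl ester (C2=C3).
2. Cutting C3–C4 and O1–C2 together gives a benzhydrol that joins ring A to C6', plus (E)-2-(4-benzyloxyphenyl)vinyl acetate. All three stereocentres of ring C arise in this one step.
3. The benzhydrol is cut at C4–C6' into a C6' arylmagnesium reagent (C8' blocked by bromine) and a ring A salicylaldehyde made from 2,4-dihydroxybenzaldehyde.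
4. Rings D, E and F with C2' and C3' are bought as (−)-epicatechin, and rings A and B as simple arenes. Ring C is the only ring built, and it is built last.
5. O7 carries a pivalate rather than an ether, so that ring A is a poor Friedel–Crafts partner for the quinone methide. Ester methanolysis and one hydrogenolysis (six benzyl ethers and C8'–Br) finish the synthesis.

Key step: step 12

Numbering: the upper flavan unit is unprimed (O1, C2 to C8a), with ring A benzo, ring C pyran and ring B the aryl group on C2. The lower epicatechin unit is primed (O1', C2' to C8a'), with ring D benzo, ring F pyran and ring E the catechol ring on C2'.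

Assumption: the sense of induction of the phosphoric acid on this quinone methide cannot be derived from precedent. The antipode that delivers the drawn configuration is chosen by a small trial.

## Route

Step 1
Reactants: 1 (−)-epicatechin (2'R,3'R)
Product: 2 tetra-O-benzylepicatechin (benzyl ethers on O5', O7' and both ring E oxygens; 3'-OH free; 2'R,3'R)
Conditions: BnBr (4.4 equiv), K2CO3 (5 equiv), DMF, Ar, 0 °C to rt
Reagents that add atoms: benzyl bromide, BrCc1ccccc1
Why: Williamson ether synthesis, in which K2CO3 ionises only the four phenols, the 3'-OH stays free, and mild base under argon avoids opening of ring F, so C2' and C3' are carried over unchanged.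

Step 2
Reactants: 2 tetra-O-benzylepicatechin
Product: 3 penta-O-benzylepicatechin (as 2, with O3' also benzylated)
Conditions: NaH (1.5 equiv), BnBr (1.3 equiv), DMF, 0 °C to rt
Reagents that add atoms: benzyl bromide, BrCc1ccccc1
Why: Williamson ether synthesis on the sodium alkoxide of the one remaining alcohol; with every phenol capped, no quinone methide pathway for epimerisation at C2' exists.

Step 3
Reactants: 3 penta-O-benzylepicatechin
Product: 4 8'-bromo-penta-O-benzylepicatechin
Conditions: NBS (1.0 equiv), CH2Cl2, −78 °C to 0 °C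
Reagents that add atoms: N-bromosuccinimide, O=C1CCC(=O)N1Br
Why: Electrophilic aromatic bromination, in which C8' is the most reactive position of the trioxygenated ring D in O-benzylated flavan-3-ols, so one equivalent of NBS at low temperature should stop at the 8'-monobromide and block this site against all later electrophiles.

Step 4
Reactants: 4 8'-bromo-penta-O-benzylepicatechin
Product: 5 8'-bromo-6'-iodo-penta-O-benzylepicatechin
Conditions: NIS (1.1 equiv), CF3CO2H (10 mol %), CH2Cl2–MeCN, dark, 0 °C to rt
Reagents that add atoms: N-iodosuccinimide, O=C1CCC(=O)N1I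
Why: Electrophilic aromatic iodination with acid-activated NIS, in which C6' is the only free position of ring D and, standing ortho to O5' and O7' and para to O1', should far outrun ring E and the benzyl rings.

Step 5
Reactants: 6 2,4-dihydroxybenzaldehyde
Product: 7 4-formyl-3-hydroxyphenyl pivalate
Conditions: PivCl (1.05 equiv), Et3N (1.1 equiv), CH2Cl2, 0 °C
Reagents that add atoms: pivaloyl chloride, CC(C)(C)C(=O)Cl
Why: Selective O-acylation, in which the 2-OH is held in a hydrogen bond to the formyl group and is hindered, so the free and more acidic 4-OH takes the bulky acyl group; the ester is chosen because it makes ring A a poor arene nucleophile in step 12.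

Step 6
Reactants: 7 4-formyl-3-hydroxyphenyl pivalate
Product: 8 3-(tert-butyldimethylsilyloxy)-4-formylphenyl pivalate
Conditions: TBSCl (1.2 equiv), imidazole (2 equiv), DMF, rt
Reagents that add atoms: tert-butyldimethylsilyl chloride, CC(C)(C)[Si](C)(C)Cl
Why: Silyl ether formation masks the acidic phenol, so that the valuable Grignard reagent of step 7 is not quenched and the aldehyde keeps its full electrophilicity.

Step 7
Reactants: 5 8'-bromo-6'-iodo-penta-O-benzylepicatechin; 8 3-(tert-butyldimethylsilyloxy)-4-formylphenyl pivalate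
Product: 10 C6'-{hydroxy[2-(tert-butyldimethylsilyloxy)-4-pivaloyloxyphenyl]methyl}-8'-bromo-penta-O-benzylepicatechin (both carbinol epimers), via aryl Grignard reagent 9 (not isolated)
Conditions: iPrMgCl·LiCl (1.1 equiv), THF, −20 °C; then 8 (1.4 equiv), −20 °C to 0 °C; sat. aq. NH4Cl
Reagents that add atoms: isopropylmagnesium chloride–lithium chloride, CC(C)[Mg]Cl.[Li+].[Cl-] (gives the magnesium and chlorine of 9 only; nothing of it remains in 10)
Why: Iodine–magnesium exchange is much faster at the carbon–iodine than at the carbon–bromine bond and is helped by the two flanking ether oxygens, and the arylmagnesium reagent then undergoes Grignard 1,2-addition to the aldehyde faster than it attacks the hindered pivalate; the carbinol centre forms as both epimers, which does not matter because it becomes planar in step 12.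

Step 8
Reactants: 10 silylated benzhydrol
Product: 11 C6'-[hydroxy(2-hydroxy-4-pivaloyloxyphenyl)methyl]-8'-bromo-penta-O-benzylepicatechin (both carbinol epimers)
Conditions: Bu4NF (1.1 equiv), AcOH (1.2 equiv), THF, 0 °C; pH 7 buffer; Et3N-deactivated silica
Reagents that add atoms: none
Why: Fluoride-induced cleavage of the aryl silyl ether (and of any silyl group that has moved to the carbinol oxygen); the acetic acid buffer protonates the phenoxide at once, so that neither pivaloyl transfer nor base-induced loss of hydroxide sets in.

Step 9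
Reactants: 12 1-(benzyloxy)-4-ethynylbenzene
Product: 13 (E)-2-[2-(4-benzyloxyphenyl)vinyl]-4,4,5,5-tetramethyl-1,3,2-dioxaborolane
Conditions: pinacolborane (1.1 equiv), Cp2ZrHCl (10 mol %), Et3N (10 mol %), neat, 60 °C
Reagents that add atoms: pinacolborane, B1OC(C)(C)C(C)(C)O1
Why: Zirconium-catalysed hydroboration of a terminal alkyne, a syn addition with boron on the terminal carbon that should give only the E alkenylboronate.

Step 10
Reactants: 13 (E)-alkenylboronate
Product: 14 potassium (E)-[2-(4-benzyloxyphenyl)vinyl]trifluoroborate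
Conditions: KHF2 (4.5 equiv, aq.), MeOH, rt
Reagents that add atoms: potassium hydrogen difluoride, [K+].[F-].F
Why: Ligand exchange of a boronic ester with bifluoride gives the crystalline trifluoroborate and leaves the alkene geometry untouched.

Step 11
Reactants: 14 potassium (E)-alkenyltrifluoroborate
Product: 15 (E)-2-(4-benzyloxyphenyl)vinyl acetate
Conditions: AcOH (3 equiv), CuBr (10 mol %), 4-(dimethylamino)pyridine (20 mol %), 4 Å MS, O2 (1 atm), MeCN, 60 °C
Reagents that add atoms: acetic acid, CC(=O)O
Why: Chan–Lam–Evans-type oxidative C–O coupling, in which the alkenyl group passes from boron to copper and is joined to acetate by reductive elimination, both with retention, so the E geometry set in step 9 is kept and the E/Z problem of aldehyde enol acetylation is avoided.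

Step 12
Reactants: 11 ortho-hydroxybenzhydrol; 15 (E)-2-(4-benzyloxyphenyl)vinyl acetate
Product: 17 (2R,3S,4S)-3-O-acetyl-7-O-pivaloyl-8'-bromo-hexa-O-benzyl derivative of the target (2,3-trans-3,4-trans ring C; benzyl on the ring B oxygen, O3', O5', O7' and both ring E oxygens), via ortho-quinone methide 16 (not isolated)
Conditions: 15 (4 equiv), 3,3'-bis(2,4,6-triisopropylphenyl)-1,1'-binaphthyl-2,2'-diyl hydrogen phosphate (10 mol %, antipode giving 2R,3S,4S), 5 Å MS, toluene, 0 °C to rt, 11 added over 8 h
Reagents that add atoms: none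
Why: Proposed new method: the phosphoric acid ionises the doubly benzylic C4–OH of 11 and keeps the resulting (E)-ortho-quinone methide 16 hydrogen-bonded at O1 inside its chiral pocket, and the acetoxy-bearing carbon of 15, made the nucleophilic end of the alkene by the para-benzyloxyphenyl group, attacks the methide carbon (C3–C4) while O1 closes on the developing para-alkoxybenzylic cation (O1–C2). The closest known reaction type is the acid-catalysed inverse-demand hetero-Diels–Alder reaction of aryl-substituted ortho-quinone methides with beta-substituted 4-alkoxystyrenes such as anethole, together with its chiral phosphoric acid version with hydroxystyrenes and enamides; an enol ester as the two-carbon partner and a methide carbon flanked by two ortho ethers are not covered by it. Ring C closes as a six-membered ring by a concerted but strongly asynchronous [4+2] addition (6-exo-trig capture of the C2 cation by O1 in the stepwise limit), and the five-membered indane alternative is shut off because both ortho positions of ring D are substituted and C5 of ring A is meta to both ring A oxygens. C2/C3 trans follows from suprafacial addition to the E alkene, backed in the stepwise limit by acetoxonium participation (O1 opens it at C2 with inversion) and by the all-equatorial shape of the product; C3/C4 trans, with the C2 and C4 aryl groups cis, follows from endo placement of ring B under the E-configured methide; the absolute sense (2R,3S,4S) follows from the face of 16 that the catalyst leaves open, and since C2' and C3' are fixed the wrong-face adduct is a diastereomer that chromatography removes. The step needs regioselectivity (aryl donor over acyloxy donor, secured by the weak donor power of the acetate oxygen) and chemoselectivity for 15 over arene attack on 16, secured by the C8' bromine, the O7 pivalate, the excess of 15 and the slow addition of 11, while the sieves bind the water so that 15 is not hydrolysed.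

Step 13
Reactants: 17 cycloadduct
Product: 18 (2R,3S,4S)-8'-bromo-hexa-O-benzyl derivative of the target with free 3-OH and 7-OH
Conditions: NaOMe (3 equiv), MeOH–THF, 0 °C to rt; AcOH quench
Reagents that add atoms: none
Why: Zemplén-type transesterification cleaves the secondary acetate and the aryl pivalate together; ring B is still an ether, so no quinone methide route to C2 epimerisation is open, and the benzyl ethers and the aryl bromide are inert.

Step 14
Reactants: 18 bromo hexabenzyl ether
Product: 19 target (2R,3S,4S; 2'R,3'R)
Conditions: H2 (1 atm), 20 % Pd(OH)2/C, NaOAc (1.5 equiv), THF–MeOH–H2O, rt; filtration under Ar, Sephadex LH-20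
Reagents that add atoms: none
Why: Catalytic hydrogenolysis cleaves the six benzyl ethers and hydrodehalogenates C8'–Br in one operation, sodium acetate takes up the HBr, and the mild conditions should leave the cyclic benzylic C2–O1 and C2'–O1' bonds and all five stereocentres alone.

## Compound list

1 | (−)-epicatechin | O[C@@H]1Cc2c(O)cc(O)cc2O[C@@H]1c1ccc(O)c(O)c1 | starting material
2 | tetra-O-benzylepicatechin (3'-OH free) | c3c(OCc6ccccc6)cc4c(c3OCc6ccccc6)C[C@@H](O)[C@@H](c3ccc(OCc6ccccc6)c(OCc6ccccc6)c3)O4 | intermediate
3 | penta-O-benzylepicatechin | c3c(OCc6ccccc6)cc4c(c3OCc6ccccc6)C[C@@H](OCc6ccccc6)[C@@H](c3ccc(OCc6ccccc6)c(OCc6ccccc6)c3)O4 | intermediate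
4 | 8'-bromo-penta-O-benzylepicatechin | c3c(OCc6ccccc6)c(Br)c4c(c3OCc6ccccc6)C[C@@H](OCc6ccccc6)[C@@H](c3ccc(OCc6ccccc6)c(OCc6ccccc6)c3)O4 | intermediate
5 | 8'-bromo-6'-iodo-penta-O-benzylepicatechin | Ic3c(OCc6ccccc6)c(Br)c4c(c3OCc6ccccc6)C[C@@H](OCc6ccccc6)[C@@H](c3ccc(OCc6ccccc6)c(OCc6ccccc6)c3)O4 | intermediate
6 | 2,4-dihydroxybenzaldehyde | O=Cc1ccc(O)cc1O | starting material
7 | 4-formyl-3-hydroxyphenyl pivalate | O=Cc1ccc(OC(=O)C(C)(C)C)cc1O | intermediate
8 | 3-(tert-butyldimethylsilyloxy)-4-formylphenyl pivalate | O=Cc1ccc(OC(=O)C(C)(C)C)cc1O[Si](C)(C)C(C)(C)C | intermediate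
9 | C6' arylmagnesium chloride of 8'-bromo-penta-O-benzylepicatechin (not isolated) | Cl[Mg]c3c(OCc6ccccc6)c(Br)c4c(c3OCc6ccccc6)C[C@@H](OCc6ccccc6)[C@@H](c3ccc(OCc6ccccc6)c(OCc6ccccc6)c3)O4 | intermediate
10 | C6'-{hydroxy[2-(tert-butyldimethylsilyloxy)-4-pivaloyloxyphenyl]methyl}-8'-bromo-penta-O-benzylepicatechin (carbinol epimers) | OC(c1ccc(OC(=O)C(C)(C)C)cc1O[Si](C)(C)C(C)(C)C)c3c(OCc6ccccc6)c(Br)c4c(c3OCc6ccccc6)C[C@@H](OCc6ccccc6)[C@@H](c3ccc(OCc6ccccc6)c(OCc6ccccc6)c3)O4 | intermediate
11 | C6'-[hydroxy(2-hydroxy-4-pivaloyloxyphenyl)methyl]-8'-bromo-penta-O-benzylepicatechin (carbinol epimers) | OC(c1ccc(OC(=O)C(C)(C)C)cc1O)c3c(OCc6ccccc6)c(Br)c4c(c3OCc6ccccc6)C[C@@H](OCc6ccccc6)[C@@H](c3ccc(OCc6ccccc6)c(OCc6ccccc6)c3)O4 | intermediate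
12 | 1-(benzyloxy)-4-ethynylbenzene | C#Cc1ccc(OCc2ccccc2)cc1 | starting material
13 | (E)-2-[2-(4-benzyloxyphenyl)vinyl]-4,4,5,5-tetramethyl-1,3,2-dioxaborolane | CC1(C)OB(/C=C/c2ccc(OCc3ccccc3)cc2)OC1(C)C | intermediate
14 | potassium (E)-[2-(4-benzyloxyphenyl)vinyl]trifluoroborate | [K+].F[B-](F)(F)/C=C/c1ccc(OCc2ccccc2)cc1 | intermediate
15 | (E)-2-(4-benzyloxyphenyl)vinyl acetate | CC(=O)O/C=C/c1ccc(OCc2ccccc2)cc1 | intermediate
16 | (E)-ring A ortho-quinone methide, ring D on the methide carbon C4 (not isolated) | O=C1C=C(OC(=O)C(C)(C)C)C=C/C1=C\c3c(OCc6ccccc6)c(Br)c4c(c3OCc6ccccc6)C[C@@H](OCc6ccccc6)[C@@H](c3ccc(OCc6ccccc6)c(OCc6ccccc6)c3)O4 | intermediate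
17 | (2R,3S,4S)-3-O-acetyl-7-O-pivaloyl-8'-bromo-hexa-O-benzyl derivative of the target | c6ccccc6COc1ccc([C@H]2Oc3cc(OC(=O)C(C)(C)C)ccc3[C@@H](c3c(OCc6ccccc6)c(Br)c4c(c3OCc6ccccc6)C[C@@H](OCc6ccccc6)[C@@H](c3ccc(OCc6ccccc6)c(OCc6ccccc6)c3)O4)[C@@H]2OC(C)=O)cc1 | intermediate
18 | (2R,3S,4S)-8'-bromo-hexa-O-benzyl derivative of the target, 3-OH and 7-OH free | c6ccccc6COc1ccc([C@H]2Oc3cc(O)ccc3[C@@H](c3c(OCc6ccccc6)c(Br)c4c(c3OCc6ccccc6)C[C@@H](OCc6ccccc6)[C@@H](c3ccc(OCc6ccccc6)c(OCc6ccccc6)c3)O4)[C@@H]2O)cc1 | intermediate
19 | CNP0263196.4 | Oc1ccc([C@H]2Oc3cc(O)ccc3[C@@H](c3c(O)cc4c(c3O)C[C@@H](O)[C@@H](c3ccc(O)c(O)c3)O4)[C@@H]2O)cc1 | target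

## Step count and risks

Total step count: 14.
Longest linear sequence: 9 steps (1, 2, 3, 4, 7, 8, 12, 13, 14).

**Step 12 (key step).**
- The enol acetate is a weak nucleophile and the methide carbon is hindered, so cycloaddition may be slow.
- Self-condensation of the quinone methide with arene rings, hydrolysis of the enol ester, or poor facial selectivity may then take over.

Fallback by known chemistry, from 11 and back at 18. The two-carbon partner becomes an enamide, whose N–H binds to the phosphoryl oxygen of the catalyst, and the C3 oxygen is brought in afterwards.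
- Commercial 4-(benzyloxy)benzonitrile is treated with MeMgBr to give the bromomagnesium ketimide F1.
- This is acetylated in the same flask with Ac2O to give N-[1-(4-benzyloxyphenyl)vinyl]acetamide F2.
- The phosphoric acid-catalysed addition of an enamide to a quinone methide generated in situ is a known reaction type. Applied to 11, it should give the 2-acetamidochroman F3, with C4 set by the catalyst (whichever antipode gives 4S).
- Catalytic TsOH in warm toluene expels acetamide and gives the (4S)-2,4-diaryl-4H-chromene F4.
- Hydroboration with BH3·THF places boron on C3 (beta to O1). The addition is syn and anti to the pseudoaxial ring D, and gives the 2,3-trans-3,4-trans C3 borane F5.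
- NaOH/H2O2 oxidises the C–B bond with retention and saponifies the pivalate, which gives 18.

**Step 7.**
- The new alkoxide sits next to the silyl ether. Transfer of the silyl group to it, followed by loss of silanolate, may start quinone methide chemistry while 9 is still present.
- The addition between two ortho-substituted partners may be slow enough for ester attack to compete.

Fallback from 5 and 7, back at 11. The silyl group is dropped altogether.
- 7 is deprotonated with iPrMgCl (1.0 equiv, THF, −78 °C) to give the chloromagnesium phenoxide of 4-formyl-3-hydroxyphenyl pivalate F6.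
- 9, made from 5 as before, is added to this magnesium-chelated aldehyde at 0 °C to rt. This is the standard entry to ortho-hydroxybenzhydrols.
- Work-up with NH4Cl gives 11 directly, so steps 6 and 8 fall away.

**Step 11.**
- Protodeboronation or oxidative homocoupling of the electron-rich styryl trifluoroborate may outrun C–O bond formation.

Fallback from 13, back at 15.
- NaBO3·4H2O in THF–water oxidises 13 to (4-benzyloxyphenyl)acetaldehyde F7.
- Enol acetylation (Ac2O, KOAc, 120 °C) gives 15 together with (Z)-2-(4-benzyloxyphenyl)vinyl acetate F8.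
- 15 is separated from F8 by chromatography and crystallisation, so the alkene geometry then rests on separation instead of on a stereospecific coupling.

## Further compounds

F1 | step 12 | bromomagnesium 1-(4-benzyloxyphenyl)ethan-1-iminide | CC(=N[Mg]Br)c1ccc(OCc2ccccc2)cc1
F2 | step 12 | N-[1-(4-benzyloxyphenyl)vinyl]acetamide | C=C(NC(C)=O)c1ccc(OCc2ccccc2)cc1
F3 | step 12 | (4S)-2-acetamido-2-(4-benzyloxyphenyl)-7-pivaloyloxychroman with the 8'-bromo-penta-O-benzylepicatechin-6'-yl group on C4 (C2 epimers) | c6ccccc6COc1ccc(C2(NC(C)=O)Oc3cc(OC(=O)C(C)(C)C)ccc3[C@@H](c3c(OCc6ccccc6)c(Br)c4c(c3OCc6ccccc6)C[C@@H](OCc6ccccc6)[C@@H](c3ccc(OCc6ccccc6)c(OCc6ccccc6)c3)O4)C2)cc1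
F4 | step 12 | (4S)-2-(4-benzyloxyphenyl)-7-pivaloyloxy-4H-chromene with the 8'-bromo-penta-O-benzylepicatechin-6'-yl group on C4 | c6ccccc6COc1ccc(C2Oc3cc(OC(=O)C(C)(C)C)ccc3[C@@H](c3c(OCc6ccccc6)c(Br)c4c(c3OCc6ccccc6)C[C@@H](OCc6ccccc6)[C@@H](c3ccc(OCc6ccccc6)c(OCc6ccccc6)c3)O4)C=2)cc1
F5 | step 12 | 2,3-trans-3,4-trans C3 borane from F4 | c6ccccc6COc1ccc([C@H]2Oc3cc(OC(=O)C(C)(C)C)ccc3[C@@H](c3c(OCc6ccccc6)c(Br)c4c(c3OCc6ccccc6)C[C@@H](OCc6ccccc6)[C@@H](c3ccc(OCc6ccccc6)c(OCc6ccccc6)c3)O4)[C@@H]2B)cc1
F6 | step 7 | chloromagnesium phenoxide of 4-formyl-3-hydroxyphenyl pivalate | O=Cc1ccc(OC(=O)C(C)(C)C)cc1O[Mg]Cl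
F7 | step 11 | (4-benzyloxyphenyl)acetaldehyde | O=CCc1ccc(OCc2ccccc2)cc1
F8 | step 11 | (Z)-2-(4-benzyloxyphenyl)vinyl acetate | CC(=O)O/C=C\c1ccc(OCc2ccccc2)cc1
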